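Larch, the flask asked about, was also the run I had followed so far, and ash was its cooler twin.

| flask | starting material | protic impurity | temperature | remark | time |
|---|---|---|---|---|---|
| larch | 2 M | 1 M | 20 °C | the very flask that is asked about, followed so far |  |
| ash | 2 M | 1 M | 15 °C | run made earlier |  |
| flask | 2.0 M | 1.00 M | 20 °C |  | 25 h |

| run | time / h | target / % | starting material / % |
|---|---|---|---|
| larch | 3.00 | 20.2 | 2.4 |
| larch | 6.00 | 23.0 | 1.7 |
| larch | 8.00 | 22.2 | 2.6 |
| larch | 12.0 | 23.2 | 2.5 |
| larch | 15.0 | 23.9 | 0 |
| larch | 20.0 | 23.6 | 0 |
| ash | 3.00 | 10.9 | 3.3 |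
| ash | 6.00 | 18.2 | 2.2 |
| ash | 8.00 | 20.2 | 0 |
| ash | 12.0 | 20.8 | 1.8 |
| ash | 15.0 | 18.3 | 1.9 |
| ash | 20.0 | 17.4 | 0.5 |

(readings scatter by 1 percentage point)

- dawn: at 25 h take out 90 % of the target then present, then wait 8.0 h
- noon: change nothing and wait 8.0 h more
- summer: at 25 h raise the temperature by 15 K, then wait 8.0 h

- target taken out counts as made

- target, in percent of the starting material first charged, at 25 h
- what to do for the largest gain in target; "none" if nothing gains more than 2 percentage points (dawn / noon / summer / none)
- target present, with what was taken out counted in, in percent of the starting material first charged, after dawn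
- target present, with what was taken out counted in, in percent of the starting material first charged, after summer

In larch the starting material stood at 2.4 % by 3.00 h, yet the last two target readings averaged 23.8 %, so most of the charge sat in something unread. But a flat reading beside a hidden remainder can be a balance, like two tanks joined by a pipe: once forward and back flows match, time drops out of their ratio. So I defined the hold-back ratio, the part of the charge that is neither target nor starting material divided by the target, an apparent equilibrium constant. Larch read 3.21.

The last two ash readings, 5.00 K cooler, gave 4.54, so the ratio read lower in the warmer flask. I assumed that the whole hidden part could return.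

Larch's early climb gave a time constant of 1.58 h, short against 8.0 h, so I expected the flask to rebalance within the wait. For the target at 25 h I kept the larch reading of 23.8 %.

I reckoned that dawn would remove 21.4 % and that the remainder would split by the same ratio, which gave 40.0 % counted in. For summer I stretched the trend between the two scattered ratios to 1.14, which gave 46.7 %. So I chose summer.

The forecast gave 23.6 % at 25 h, 24 % after dawn and 24 % after summer and chose none, saying “With no feed left, taking product out or heating should gain little”.

The flask gave 23.3 % at 25 h, 37.4 % after dawn and 60.0 % after summer, so the choice was summer, gaining 37 percentage points.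

    starting material ⇌ intermediate (K = 33.0, k = 0.0179 min⁻¹, Ea = 97.0 kJ mol⁻¹, ΔH = −41.0 kJ mol⁻¹)
    intermediate ⇌ target (K = 13.8, k = 0.00558 min⁻¹, Ea = 86.0 kJ mol⁻¹, ΔH = 46.0 kJ mol⁻¹)
    target ⇌ isomer of the product (K = 2.40, k = 0.00339 min⁻¹, Ea = 95.0 kJ mol⁻¹, ΔH = −90.0 kJ mol⁻¹)
    starting material + protic impurity → quenched substrate (k = 0.00303 M⁻¹ min⁻¹, Ea = 75.0 kJ mol⁻¹)
    starting material ⇌ dormant form (K = 10.0, k = 0.0239 min⁻¹, Ea = 84.0 kJ mol⁻¹, ΔH = −58.0 kJ mol⁻¹)
    (constants at 20 °C)

The scheme gives quenched substrate no way back, so I took it out of the ratio. The flask at 25.0 h then read 2.74. I applied this to the neighbour flask with [protic impurity] at 1.7 M, where after 25.0 h quenched substrate stood at 19.4 % and starting material at 0.628 %. What remained, split by that ratio, came to 21.4 % of target. The neighbour flask held 21.5 % of target.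

All runs were computed for an exercise; noise was put on by code.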